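Clerodane numbering is used. The target is a cis-fused decalin whose ring A (C1–C5, C10) is a diosphenol with an exocyclic C4=C18 methylene and whose C5 is quaternary. Everything rests on cutting ring A at C1–C2 and at the ring-fusion bond C5–C10: an intramolecular Diels–Alder reaction of an open-chain triene closes rings A and B together and sets C5 and C10 from the stereocentres C7, C8 and C9 already in the tether. The precursor joins a (Z,E)-2,3-bis(silyloxy)diene (C2=C3–C4=C5) to an (E)-vinyl sulfone (C1=C10); the sulfone activates the dienophile and later leaves to unveil the C1=C2 enol double bond.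

Key step: step 16

Numbering: every intermediate carries the clerodane locants of the target (C1–C10 decalin carbons, C11–C16 side chain, C17 methyl on C8, C18 methylene on C4, C19 methyl on C5, C20 methyl on C9).

Assumption: the (S,S)-configured boron controller of step 6 is taken to deliver the (8S,9R) acid 13; the antipodal controller would be used instead if the sense of induction proves opposite.

**Step 1**
Reactants: 1 (R)-citronellol
Product: 2 (R)-citronellyl triethylsilyl ether
Conditions: TESCl, imidazole, CH2Cl2, 0 °C → rt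
Reagents that add atoms: triethylsilyl chloride, CC[Si](Cl)(CC)CC
Why: Standard silylation of the primary alcohol (silyl ether protection) masks C15 until the late oxidation; C13 is untouched.

**Step 2**
Reactants: 2 (R)-citronellyl triethylsilyl ether
Product: 4 (4R)-4-methyl-6-(triethylsilyloxy)hexanal, via ozonide 3 (not isolated)
Conditions: O3, CH2Cl2, −78 °C; then PPh3, −78 °C → rt
Reagents that add atoms: ozone, [O-][O+]=O
Why: Ozonolysis with reductive work-up cleaves the only alkene and leaves C9 as an aldehyde carbon.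

**Step 3**
Reactants: 4 (4R)-4-methyl-6-(triethylsilyloxy)hexanal
Product: 5 (3R)-3-methylhept-6-yn-1-yl triethylsilyl ether
Conditions: Ohira–Bestmann reagent, K2CO3, MeOH, 0 °C → rt
Reagents that add atoms: dimethyl (1-diazo-2-oxopropyl)phosphonate, CC(=O)C(=[N+]=[N-])P(=O)(OC)OC
Why: Seyferth–Gilbert homologation (Ohira–Bestmann variant) converts the enolisable aldehyde into the terminal alkyne C9≡C10 under mild base.

**Step 4**
Reactants: 5 (3R)-3-methylhept-6-yn-1-yl triethylsilyl ether
Product: 8 (2E,6R)-3,6-dimethyl-8-(triethylsilyloxy)oct-2-en-1-ol, via alkenylalane 6 (not isolated), via lithium alanate 7 (not isolated)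
Conditions: Me3Al, Cp2ZrCl2 (cat.), CH2Cl2, rt; then n-BuLi, THF/hexane, 0 °C; then (CH2O)n, rt; aq. KNaC4H4O6 (tartrate)
Reagents that add atoms: trimethylaluminium, C[Al](C)C; paraformaldehyde (as formaldehyde), C=O
Why: Zirconium-catalysed syn-methylalumination of the terminal alkyne puts C20 on C9 cis to aluminium, and hydroxymethylation of the ate complex with retention should give the E allylic alcohol (C11 trans to C1).

**Step 5**
Reactants: 8 (2E,6R)-3,6-dimethyl-8-(triethylsilyloxy)oct-2-en-1-ol; 9 propanoyl chloride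
Product: 10 (2E,6R)-3,6-dimethyl-8-(triethylsilyloxy)oct-2-enyl propanoate
Conditions: pyridine, DMAP (cat.), CH2Cl2, 0 °C
Reagents that add atoms: none
Why: Plain O-acylation installs the propanoate (C7, C8, C17) needed for the ester-enolate rearrangement.

**Step 6**
Reactants: 10 (2E,6R)-3,6-dimethyl-8-(triethylsilyloxy)oct-2-enyl propanoate
Product: 13 (2S,3R,6R)-3-ethenyl-2,3,6-trimethyl-8-(triethylsilyloxy)octanoic acid, via boron ketene acetal 11 (not isolated), via acyloxyborane 12 (not isolated)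
Conditions: (4S,5S)-2-bromo-1,3-bis[3,5-bis(trifluoromethyl)phenylsulfonyl]-4,5-diphenyl-1,3,2-diazaborolidine (prepared beforehand from the bis-sulfonamide and BBr3), i-Pr2NEt, CH2Cl2, −78 °C; then −20 °C → rt; aq. work-up
Reagents that add atoms: none
Why: Enantioselective boron-mediated Ireland–Claisen rearrangement: in the chair transition state the Z(O) enolate (i-Pr2NEt/CH2Cl2) places C17 equatorial and the E alkene places C11 equatorial with C20 axial, which sets the C8/C9 relationship (C17 anti to C20 along C7–C8–C9–C10) and the quaternary C9, while the C2-symmetric controller chooses the enolate face.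

**Step 7**
Reactants: 13 (2S,3R,6R)-3-ethenyl-2,3,6-trimethyl-8-(triethylsilyloxy)octanoic acid
Product: 14 (2S,3R,6R)-3-ethenyl-2,3,6-trimethyl-8-(triethylsilyloxy)octan-1-ol
Conditions: LiAlH4, Et2O, 0 °C → rt
Reagents that add atoms: none
Why: Hydride reduction of the acid to the C7 primary alcohol leaves the silyl ether and the vinyl group intact.

**Step 8**
Reactants: 14 (2S,3R,6R)-3-ethenyl-2,3,6-trimethyl-8-(triethylsilyloxy)octan-1-ol
Product: 15 (2S,3R,6R)-3-ethenyl-2,3,6-trimethyl-8-(triethylsilyloxy)octanal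
Conditions: Dess–Martin periodinane, NaHCO3, CH2Cl2, 0 °C → rt
Reagents that add atoms: none
Why: Buffered Dess–Martin oxidation gives the C7 aldehyde without epimerising C8.

**Step 9**
Reactants: 15 (2S,3R,6R)-3-ethenyl-2,3,6-trimethyl-8-(triethylsilyloxy)octanal; 16 tributyl(propa-1,2-dienyl)stannane
Product: 17 (4S,5S,6R,9R)-6-ethenyl-5,6,9-trimethyl-11-(triethylsilyloxy)undec-1-yn-4-ol
Conditions: BF3·OEt2, CH2Cl2, −78 °C
Reagents that add atoms: none
Why: Lewis-acid-mediated SE2′ propargylation through an open transition state should follow the Felkin–Anh model, with the quaternary C9 as the large group, and give the 7,8-syn carbinol at C7.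

**Step 10**
Reactants: 17 (4S,5S,6R,9R)-6-ethenyl-5,6,9-trimethyl-11-(triethylsilyloxy)undec-1-yn-4-ol
Product: 19 (1E,4S,5S,6R,9R)-6-ethenyl-1-iodo-2,5,6,9-tetramethyl-11-(triethylsilyloxy)undec-1-en-4-ol, via alkenylalane 18 (not isolated)
Conditions: Me3Al, Cp2ZrCl2 (cat.), ClCH2CH2Cl, rt; then I2, THF, −30 → 0 °C
Reagents that add atoms: trimethylaluminium, C[Al](C)C; iodine, II
Why: Zirconium-catalysed syn-methylalumination (the free hydroxyl is carried as its aluminium alkoxide) followed by iodinolysis with retention fixes C19 on C5 and the E geometry of C4=C5 (C6 trans to the C4 substituent).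

**Step 11**
Reactants: 19 (1E,4S,5S,6R,9R)-6-ethenyl-1-iodo-2,5,6,9-tetramethyl-11-(triethylsilyloxy)undec-1-en-4-ol
Product: 20 (1E,4S,5S,6R,9R)-6-ethenyl-1-iodo-2,5,6,9-tetramethyl-11-(triethylsilyloxy)undec-1-en-4-yl acetate
Conditions: Ac2O, DMAP, pyridine, CH2Cl2, rt
Reagents that add atoms: acetic anhydride, CC(=O)OC(C)=O
Why: DMAP-catalysed acetylation installs the C7 acetate of the target once all strongly nucleophilic organometallic steps are over.

**Step 12**
Reactants: 20 (1E,4S,5S,6R,9R)-6-ethenyl-1-iodo-2,5,6,9-tetramethyl-11-(triethylsilyloxy)undec-1-en-4-yl acetate; 21 (tert-butyldimethylsilyloxy)acetaldehyde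
Product: 22 (3E,6S,7S,8R,11R)-1-(tert-butyldimethylsilyloxy)-8-ethenyl-2-hydroxy-4,7,8,11-tetramethyl-13-(triethylsilyloxy)tridec-3-en-6-yl acetate (both C3 epimers)
Conditions: CrCl2, NiCl2 (cat.), DMSO, rt
Reagents that add atoms: none
Why: Nozaki–Hiyama–Kishi coupling adds the alkenyl unit to the aldehyde with retention of alkene geometry and tolerates the acetate; the new C3 carbinol is formed without control because it is oxidised in the next step.

**Step 13**
Reactants: 22 (3E,6S,7S,8R,11R)-1-(tert-butyldimethylsilyloxy)-8-ethenyl-2-hydroxy-4,7,8,11-tetramethyl-13-(triethylsilyloxy)tridec-3-en-6-yl acetate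
Product: 23 (3E,6S,7S,8R,11R)-1-(tert-butyldimethylsilyloxy)-8-ethenyl-4,7,8,11-tetramethyl-2-oxo-13-(triethylsilyloxy)tridec-3-en-6-yl acetate
Conditions: Dess–Martin periodinane, NaHCO3, CH2Cl2, 0 °C
Reagents that add atoms: none
Why: Dess–Martin oxidation of the allylic alcohol gives the E enone with the C2 silyloxymethylene in place.

**Step 14**
Reactants: 23 (3E,6S,7S,8R,11R)-1-(tert-butyldimethylsilyloxy)-8-ethenyl-4,7,8,11-tetramethyl-2-oxo-13-(triethylsilyloxy)tridec-3-en-6-yl acetate
Product: 25 vinyl sulfone: enone 23 in which the C9 ethenyl group has become (E)-2-(phenylsulfonyl)ethenyl, via iodosulfone 24 (not isolated)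
Conditions: PhSO2Na, I2, EtOAc/H2O, visible light, rt; then Et3N, CH2Cl2, 0 °C
Reagents that add atoms: sodium benzenesulfinate, [Na+].[O-]S(=O)c1ccccc1
Why: Radical iodosulfonylation puts PhSO2 on the terminal C1 and iodine on C10, and because C9 is quaternary the dehydroiodination can only run towards C1, giving the E vinyl sulfone; the electron-poor enone alkene should not compete and the weak base spares the C7 acetate.

**Step 15**
Reactants: 25 vinyl sulfone
Product: 27 triene: (2Z,4E)-2,3-bis(tert-butyldimethylsilyloxy)diene C2=C3–C4=C5 linked through C6–C9 to the (E)-vinyl sulfone C1=C10, via lithium enolate 26 (not isolated)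
Conditions: LiN(SiMe3)2, THF, −78 °C; then TBSOTf, −78 °C; Et3N quench
Reagents that add atoms: tert-butyldimethylsilyl trifluoromethanesulfonate, CC(C)(C)[Si](C)(C)OS(=O)(=O)C(F)(F)F
Why: Kinetic deprotonation at the oxygen-activated C2 and O-silylation (silyl enol ether formation) give the cross-conjugated diene, the Z(O) enolate placing the C2 silyloxy group outside (cis to the C3 oxygen).

**Step 16**
Reactants: 27 triene
Product: 28 cis-fused adduct: 7-acetoxy-2,3-bis(tert-butyldimethylsilyloxy)-1-(phenylsulfonyl)-15-(triethylsilyloxy)-18-norclerod-3-ene (H-10/C19/H-2/PhSO2 on one face of ring A)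
Conditions: PhMe (0.01 M), BHT (cat.), 110 °C, base-washed sealed tube
Reagents that add atoms: none
Why: On heating, the electron-rich (2Z,4E)-2,3-bis(silyloxy)diene C2=C3–C4=C5 and the sulfonyl-activated alkene C1=C10 undergo a concerted, asynchronous, suprafacial [4+2] cycloaddition that forms C1–C2 and C5–C10 together; the closest known reaction type is the intramolecular Diels–Alder reaction of 1,7,9-decatrienes that carry a 2-silyloxydiene and a terminally activated (vinyl sulfone) dienophile. Ring A (C1, C2, C3, C4, C5, C10) closes by the cycloaddition itself as a cyclohexene bearing the C3 silyl enol ether, and ring B (C5–C10) closes through the C5–C10 bond with the four-atom tether C6–C9 folded as a chair. The cis fusion at C5/C10 comes from the transition state with the tether endo and PhSO2 exo on a diene whose C19 methyl is inside and C6 outside, and the face is fixed by the chair tether that keeps the C7 acetate, the C8 methyl and the C11 chain equatorial with only C20 axial, which places C19 anti to C20 as in the target. C1 and C2 are also set (PhSO2 cis to H-10, trans to the C2 silyloxy group) but are erased in step 17. The step needs cis over trans fusion and one diene face: the trans (tether-exo) transition state would put the bulky PhSO2 group endo over the silyloxy-substituted diene and suffers a syn-pentane C19/C20 contact, the other cis face would force three tether substituents axial, and the regiochemistry is fixed by the tether. The sulfone activation should keep the temperature below that of a 1,5-hydrogen shift in the diene.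

**Step 17**
Reactants: 28 cis-fused adduct
Product: 31 7-acetoxy-2-(tert-butyldimethylsilyloxy)-15-(triethylsilyloxy)cleroda-1,4(18)-dien-3-one, via Mannich base 29 (not isolated), via ammonium iodide 30 (not isolated)
Conditions: Me2N=CH2+ I− (Eschenmoser's salt), CH2Cl2, rt; then MeI, rt, evaporate; then DBU, CH2Cl2, 0 °C → rt
Reagents that add atoms: N,N-dimethylmethyleneiminium iodide (Eschenmoser's salt), C=[N+](C)C.[I-]
Why: Mannich reaction of the regiodefined silyl enol ether at C4, then quaternisation and two E1cB eliminations (trimethylamine from C18, giving C4=C18; benzenesulfinate from C1 via the C2 enolate, giving C1=C2) deliver the cross-conjugated dienone and remove the transient stereocentres C1, C2 and C4.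

**Step 18**
Reactants: 31 7-acetoxy-2-(tert-butyldimethylsilyloxy)-15-(triethylsilyloxy)cleroda-1,4(18)-dien-3-one
Product: 32 7-acetoxy-2-(tert-butyldimethylsilyloxy)-15-hydroxycleroda-1,4(18)-dien-3-one
Conditions: AcOH/THF/H2O (3:1:1), rt
Reagents that add atoms: none
Why: Mild acidic hydrolysis removes the primary triethylsilyl ether selectively, since the TBS ether on the diosphenol oxygen is phenol-like and should be acid-stable.

**Step 19**
Reactants: 32 7-acetoxy-2-(tert-butyldimethylsilyloxy)-15-hydroxycleroda-1,4(18)-dien-3-one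
Product: 33 7-acetoxy-2-(tert-butyldimethylsilyloxy)-3-oxocleroda-1,4(18)-dien-15-oic acid
Conditions: TEMPO (cat.), PhI(OAc)2, MeCN/H2O, rt
Reagents that add atoms: water, O
Why: Oxoammonium-mediated (TEMPO/PhI(OAc)2) oxidation takes the primary alcohol to the acid through the aldehyde hydrate while the enol oxygen is still protected and the enone and acetate are untouched.

**Step 20**
Reactants: 33 7-acetoxy-2-(tert-butyldimethylsilyloxy)-3-oxocleroda-1,4(18)-dien-15-oic acid
Product: 34 (5S,7S,8S,9R,10R,13R)-7-acetoxy-2-hydroxy-3-oxocleroda-1,4(18)-dien-15-oic acid (target)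
Conditions: HF·pyridine, pyridine, THF, 0 °C
Reagents that add atoms: none
Why: Fluoride cleavage of the Si–O bond of the enol silyl ether releases the diosphenol under buffered conditions that spare the acetate and the exocyclic enone.

**Compound list**

1 | (R)-citronellol, (3R)-3,7-dimethyloct-6-en-1-ol | CC(C)=CCC[C@@H](C)CCO | starting material
2 | (R)-citronellyl triethylsilyl ether | CC(C)=CCC[C@@H](C)CCO[Si](CC)(CC)CC | intermediate
3 | ozonide of 2 (1,2,4-trioxolane) | CC1(C)OOC(CC[C@@H](C)CCO[Si](CC)(CC)CC)O1 | intermediate (not isolated)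
4 | (4R)-4-methyl-6-(triethylsilyloxy)hexanal | O=CCC[C@@H](C)CCO[Si](CC)(CC)CC | intermediate
5 | (3R)-3-methylhept-6-yn-1-yl triethylsilyl ether | C#CCC[C@@H](C)CCO[Si](CC)(CC)CC | intermediate
6 | (E)-alkenyl(dimethyl)alane from 5 (Al on C10, C20 cis to Al) | C[Al](C)/C=C(\C)CC[C@@H](C)CCO[Si](CC)(CC)CC | intermediate (not isolated)
7 | lithium butyl(dimethyl)alkenylalanate | [Li+].CCCC[Al-](C)(C)/C=C(\C)CC[C@@H](C)CCO[Si](CC)(CC)CC | intermediate (not isolated)
8 | (2E,6R)-3,6-dimethyl-8-(triethylsilyloxy)oct-2-en-1-ol | OC/C=C(\C)CC[C@@H](C)CCO[Si](CC)(CC)CC | intermediate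
9 | propanoyl chloride | CCC(=O)Cl | starting material
10 | (2E,6R)-3,6-dimethyl-8-(triethylsilyloxy)oct-2-enyl propanoate | CCC(=O)OC/C=C(\C)CC[C@@H](C)CCO[Si](CC)(CC)CC | intermediate
11 | Z(O) boron ketene acetal of 10 on the (4S,5S)-diazaborolidine | C/C=C(\OB1N(S(=O)(=O)c2cc(C(F)(F)F)cc(C(F)(F)F)c2)[C@@H](c2ccccc2)[C@H](c2ccccc2)N1S(=O)(=O)c2cc(C(F)(F)F)cc(C(F)(F)F)c2)OC/C=C(\C)CC[C@@H](C)CCO[Si](CC)(CC)CC | intermediate (not isolated)
12 | acyloxyborane of acid 13 | C=C[C@@](C)(CC[C@@H](C)CCO[Si](CC)(CC)CC)[C@H](C)C(=O)OB1N(S(=O)(=O)c2cc(C(F)(F)F)cc(C(F)(F)F)c2)[C@@H](c2ccccc2)[C@H](c2ccccc2)N1S(=O)(=O)c2cc(C(F)(F)F)cc(C(F)(F)F)c2 | intermediate (not isolated)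
13 | (2S,3R,6R)-3-ethenyl-2,3,6-trimethyl-8-(triethylsilyloxy)octanoic acid | C=C[C@@](C)(CC[C@@H](C)CCO[Si](CC)(CC)CC)[C@H](C)C(=O)O | intermediate
14 | (2S,3R,6R)-3-ethenyl-2,3,6-trimethyl-8-(triethylsilyloxy)octan-1-ol | C=C[C@@](C)(CC[C@@H](C)CCO[Si](CC)(CC)CC)[C@H](C)CO | intermediate
15 | (2S,3R,6R)-3-ethenyl-2,3,6-trimethyl-8-(triethylsilyloxy)octanal | C=C[C@@](C)(CC[C@@H](C)CCO[Si](CC)(CC)CC)[C@H](C)C=O | intermediate
16 | tributyl(propa-1,2-dienyl)stannane | C=C=C[Sn](CCCC)(CCCC)CCCC | starting material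
17 | (4S,5S,6R,9R)-6-ethenyl-5,6,9-trimethyl-11-(triethylsilyloxy)undec-1-yn-4-ol | C=C[C@@](C)(CC[C@@H](C)CCO[Si](CC)(CC)CC)[C@H](C)[C@@H](O)CC#C | intermediate
18 | (E)-alkenyl(dimethyl)alane from 17, C7 oxygen as dimethylaluminium alkoxide | C=C[C@@](C)(CC[C@@H](C)CCO[Si](CC)(CC)CC)[C@H](C)[C@@H](O[Al](C)C)C/C(C)=C/[Al](C)C | intermediate (not isolated)
19 | (1E,4S,5S,6R,9R)-6-ethenyl-1-iodo-2,5,6,9-tetramethyl-11-(triethylsilyloxy)undec-1-en-4-ol | C=C[C@@](C)(CC[C@@H](C)CCO[Si](CC)(CC)CC)[C@H](C)[C@@H](O)C/C(C)=C/I | intermediate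
20 | (1E,4S,5S,6R,9R)-6-ethenyl-1-iodo-2,5,6,9-tetramethyl-11-(triethylsilyloxy)undec-1-en-4-yl acetate | C=C[C@@](C)(CC[C@@H](C)CCO[Si](CC)(CC)CC)[C@H](C)[C@@H](OC(C)=O)C/C(C)=C/I | intermediate
21 | (tert-butyldimethylsilyloxy)acetaldehyde | O=CCO[Si](C)(C)C(C)(C)C | starting material
22 | (3E,6S,7S,8R,11R)-1-(tert-butyldimethylsilyloxy)-8-ethenyl-2-hydroxy-4,7,8,11-tetramethyl-13-(triethylsilyloxy)tridec-3-en-6-yl acetate, both C3 epimers | C=C[C@@](C)(CC[C@@H](C)CCO[Si](CC)(CC)CC)[C@H](C)[C@@H](OC(C)=O)C/C(C)=C/C(O)CO[Si](C)(C)C(C)(C)C | intermediate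
23 | (3E,6S,7S,8R,11R)-1-(tert-butyldimethylsilyloxy)-8-ethenyl-4,7,8,11-tetramethyl-2-oxo-13-(triethylsilyloxy)tridec-3-en-6-yl acetate | C=C[C@@](C)(CC[C@@H](C)CCO[Si](CC)(CC)CC)[C@H](C)[C@@H](OC(C)=O)C/C(C)=C/C(=O)CO[Si](C)(C)C(C)(C)C | intermediate
24 | iodosulfone: 23 with I on C10 and PhSO2 on C1 (C10 epimers) | O=S(=O)(c1ccccc1)CC(I)[C@@](C)(CC[C@@H](C)CCO[Si](CC)(CC)CC)[C@H](C)[C@@H](OC(C)=O)C/C(C)=C/C(=O)CO[Si](C)(C)C(C)(C)C | intermediate (not isolated)
25 | vinyl sulfone: 23 with an (E)-2-(phenylsulfonyl)ethenyl group on C9 | O=S(=O)(c1ccccc1)/C=C/[C@@](C)(CC[C@@H](C)CCO[Si](CC)(CC)CC)[C@H](C)[C@@H](OC(C)=O)C/C(C)=C/C(=O)CO[Si](C)(C)C(C)(C)C | intermediate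
26 | lithium Z(O) enolate of 25 (C2=C3) | [Li+].O=S(=O)(c1ccccc1)/C=C/[C@@](C)(CC[C@@H](C)CCO[Si](CC)(CC)CC)[C@H](C)[C@@H](OC(C)=O)C/C(C)=C/C([O-])=C/O[Si](C)(C)C(C)(C)C | intermediate (not isolated)
27 | triene: (2Z,4E)-2,3-bis(tert-butyldimethylsilyloxy)diene joined to the (E)-vinyl sulfone | O=S(=O)(c1ccccc1)/C=C/[C@@](C)(CC[C@@H](C)CCO[Si](CC)(CC)CC)[C@H](C)[C@@H](OC(C)=O)C/C(C)=C/C(O[Si](C)(C)C(C)(C)C)=C/O[Si](C)(C)C(C)(C)C | intermediate
28 | cis-fused adduct: 7-acetoxy-2,3-bis(tert-butyldimethylsilyloxy)-1-(phenylsulfonyl)-15-(triethylsilyloxy)-18-norclerod-3-ene | C1=C(O[Si](C)(C)C(C)(C)C)[C@H](O[Si](C)(C)C(C)(C)C)[C@@H](S(=O)(=O)c3ccccc3)[C@@H]2[C@@](C)(CC[C@@H](C)CCO[Si](CC)(CC)CC)[C@H](C)[C@@H](OC(C)=O)C[C@]12C | intermediate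
29 | Mannich base: 3-ketone with CH2NMe2 on C4 (C4 epimers) | CN(C)CC1C(=O)[C@H](O[Si](C)(C)C(C)(C)C)[C@@H](S(=O)(=O)c3ccccc3)[C@@H]2[C@@](C)(CC[C@@H](C)CCO[Si](CC)(CC)CC)[C@H](C)[C@@H](OC(C)=O)C[C@]12C | intermediate (not isolated)
30 | trimethylammonium iodide of 29 | [I-].C[N+](C)(C)CC1C(=O)[C@H](O[Si](C)(C)C(C)(C)C)[C@@H](S(=O)(=O)c3ccccc3)[C@@H]2[C@@](C)(CC[C@@H](C)CCO[Si](CC)(CC)CC)[C@H](C)[C@@H](OC(C)=O)C[C@]12C | intermediate (not isolated)
31 | 7-acetoxy-2-(tert-butyldimethylsilyloxy)-15-(triethylsilyloxy)cleroda-1,4(18)-dien-3-one | C=C1C(=O)C(O[Si](C)(C)C(C)(C)C)=C[C@@H]2[C@@](C)(CC[C@@H](C)CCO[Si](CC)(CC)CC)[C@H](C)[C@@H](OC(C)=O)C[C@]12C | intermediate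
32 | 7-acetoxy-2-(tert-butyldimethylsilyloxy)-15-hydroxycleroda-1,4(18)-dien-3-one | C=C1C(=O)C(O[Si](C)(C)C(C)(C)C)=C[C@@H]2[C@@](C)(CC[C@@H](C)CCO)[C@H](C)[C@@H](OC(C)=O)C[C@]12C | intermediate
33 | 7-acetoxy-2-(tert-butyldimethylsilyloxy)-3-oxocleroda-1,4(18)-dien-15-oic acid | C=C1C(=O)C(O[Si](C)(C)C(C)(C)C)=C[C@@H]2[C@@](C)(CC[C@@H](C)CC(=O)O)[C@H](C)[C@@H](OC(C)=O)C[C@]12C | intermediate
34 | (5S,7S,8S,9R,10R,13R)-7-acetoxy-2-hydroxy-3-oxocleroda-1,4(18)-dien-15-oic acid | C=C1C(=O)C(O)=C[C@@H]2[C@@](C)(CC[C@@H](C)CC(=O)O)[C@H](C)[C@@H](OC(C)=O)C[C@]12C | target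

**Step count and risks**

Total step count: 20. Longest linear sequence: 20 steps (fully linear from 1).

Steps most likely to fail:

1. Step 16 (key step). The tether-exo transition state may compete and give the trans-fused decalin, or the cycloaddition may be slow because of the inside C19 methyl and the opposed donor effects of the two silyloxy groups, letting diene decomposition take over. Fallback (sets out from enone 23, comes back at dienone 31): the two bonds are made one after the other by a Robinson-type annulation. Aldehyde-selective Wacker oxidation of the C9 vinyl group (PdCl2(PhCN)2, CuCl2, AgNO2, O2, t-BuOH/MeNO2) gives the C1 aldehyde F1. Pyrrolidine/AcOH then brings about 6-exo Michael addition of the enamine carbon C10 to the enone carbon C5 and, in the same flask, aldol condensation of C2 onto C1, giving the bicyclic silyloxy enone F2; its ring fusion can equilibrate at C10. C4 methylenation through the Mannich base F3 (LiN(SiMe3)2, Eschenmoser's salt; MeI, then NaHCO3) gives 31.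

2. Step 6. The rearrangement onto the fully substituted alkene terminus may be slow, enolate geometry may not be cleanly Z(O), or the controller may discriminate the enolate faces poorly, eroding both the C8/C9 ratio and the absolute configuration. Fallback (sets out from ester 10, comes back at alcohol 14): an Ireland–Claisen rearrangement under achiral conditions (LiN(i-Pr)2, Me3SiCl, THF/DMPU, −78 °C → rt) should give acid 13 together with its (8R,9S) diastereomer F4. The mixture is acylated onto (S)-4-benzyl-2-oxazolidinone (PivCl, Et3N, LiCl), the imide of 13, F5, is separated from the imide of F4, F6, by chromatography or crystallisation, and LiBH4 reduction of F5 gives 14 directly.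

3. Step 14. Sulfonyl radical addition to the neopentyl-type vinyl group may be slow, the C10 radical may cyclise onto the enone before it takes up iodine, or the base may trigger vinylogous loss of the C7 acetate. Fallback (sets out from enone 23, comes back at vinyl sulfone 25): chemoselective ozonolysis of the monosubstituted alkene (O3, pyridine, CH2Cl2, −78 °C, stopped at an indicator end point; PPh3) gives the neopentyl aldehyde F7, and Horner–Wadsworth–Emmons olefination with diethyl (phenylsulfonylmethyl)phosphonate (LiCl, i-Pr2NEt, MeCN) should give 25 with E geometry.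

**Further compounds**

F1 | step 16 | C1 aldehyde: 23 with the C9 ethenyl group oxidised to CH2CHO | O=CC[C@@](C)(CC[C@@H](C)CCO[Si](CC)(CC)CC)[C@H](C)[C@@H](OC(C)=O)C/C(C)=C/C(=O)CO[Si](C)(C)C(C)(C)C
F2 | step 16 | 7-acetoxy-2-(tert-butyldimethylsilyloxy)-15-(triethylsilyloxy)-18-norclerod-1-en-3-one | C1C(=O)C(O[Si](C)(C)C(C)(C)C)=C[C@@H]2[C@@](C)(CC[C@@H](C)CCO[Si](CC)(CC)CC)[C@H](C)[C@@H](OC(C)=O)C[C@]12C
F3 | step 16 | Mannich base of F2 (CH2NMe2 on C4) | CN(C)CC1C(=O)C(O[Si](C)(C)C(C)(C)C)=C[C@@H]2[C@@](C)(CC[C@@H](C)CCO[Si](CC)(CC)CC)[C@H](C)[C@@H](OC(C)=O)C[C@]12C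
F4 | step 6 | (2R,3S,6R)-3-ethenyl-2,3,6-trimethyl-8-(triethylsilyloxy)octanoic acid | C=C[C@](C)(CC[C@@H](C)CCO[Si](CC)(CC)CC)[C@@H](C)C(=O)O
F5 | step 6 | N-acyl (S)-4-benzyl-2-oxazolidinone of acid 13 | C=C[C@@](C)(CC[C@@H](C)CCO[Si](CC)(CC)CC)[C@H](C)C(=O)N1C(=O)OC[C@@H]1Cc1ccccc1
F6 | step 6 | N-acyl (S)-4-benzyl-2-oxazolidinone of acid F4 | C=C[C@](C)(CC[C@@H](C)CCO[Si](CC)(CC)CC)[C@@H](C)C(=O)N1C(=O)OC[C@@H]1Cc1ccccc1
F7 | step 14 | C10 aldehyde: 23 with the C9 ethenyl group cleaved to CHO | O=C[C@@](C)(CC[C@@H](C)CCO[Si](CC)(CC)CC)[C@H](C)[C@@H](OC(C)=O)C/C(C)=C/C(=O)CO[Si](C)(C)C(C)(C)C
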